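The data are simulated on assumed constants, noise included.

In the first 0.833 d, Wednesday's flask, charged with 6.88 times the D of Friday's, gained E about 3.17 times as fast. We want to know how this comparison drifts, and where it leaves E in three new flasks.

| flask | J | D | remark | time |
|---|---|---|---|---|
| Friday's | 10 mM | 16 mM | run made earlier |  |
| Wednesday's | 10 mM | 110 mM | run made earlier |  |
| zeta | 10 mM | 30.0 mM |  | 10 d |
| alpha | 10 mM | 60.0 mM |  | 10 d |
| epsilon | 10 mM | 120 mM |  | 10 d |

| run | time / d | J / % | E / % |
|---|---|---|---|
| Friday's | 0.833 | 74.9 | 2.4 |
| Friday's | 1.67 | 63.8 | 5.3 |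
| Friday's | 2.50 | 58.3 | 9.4 |
| Friday's | 3.00 | 54.9 | 11.5 |
| Friday's | 4.00 | 51.0 | 14.3 |
| Friday's | 5.00 | 46.0 | 17.9 |
| Wednesday's | 0.833 | 73.9 | 7.6 |
| Wednesday's | 1.67 | 57.1 | 16.4 |
| Wednesday's | 2.50 | 47.3 | 23.4 |
| Wednesday's | 3.00 | 43.5 | 26.0 |
| Wednesday's | 4.00 | 34.4 | 32.1 |
| Wednesday's | 5.00 | 29.2 | 36.6 |

(standard deviation of a reading: 0.5 percentage points)

- the analysis behind the earlier runs scatters by 0.5 percentage points, standard deviation
- at the start none of J is in solution
- what has only dissolved of J counts as not reacted

- part of the J that has reacted (what has only dissolved counts as not reacted) at the end, zeta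
- part of the J that has reacted (what has only dissolved counts as not reacted) at the end, alpha
- part of the J that has reacted (what has only dissolved counts as not reacted) at the end, epsilon
- what raising the concentration of D from its lowest to its highest value here does to the part of the J that has reacted (what has only dissolved counts as not reacted) (changes below 5 percentage points count as none) (it rises / it falls / no change)

1. We read the gap between the charge and J plus E as dissolved J. In Friday's flask it rises from 22.7% at 0.833 d to 36.1% at 5.00 d, and in Wednesday's it reaches 34.2%. So we take it as steady late on, with E forming pseudo-first-order in D.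

2. Between 3.00 d and 5.00 d, Wednesday's gain is 1.66 times Friday's. The advantage has shrunk, so we suppose D destroys itself, second order: c_D is the charge divided by one plus the charge over c_top, and c_top falls inversely with time.

3. Matching that ratio at 4.00 d gives 13.8 mM for c_top, the ceiling, the value c_D tends to at that time as the charge grows.

4. Integrating the gain of E gives a weight 24 percentage points, which multiplies the logarithm of the ratio of the two denominators, those at 10 d and at 5.00 d.

5. For E at 5.00 d we lay a straight line through the two runs against the logarithm of the charge of D, read between them for zeta and alpha and extended past Wednesday's charge for epsilon: 24.0%, 30.7% and 37.4%.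

6. Adding the late gains, we commit to 37.1% for zeta, 45.3% for alpha and 53.0% for epsilon.

The forecast, holding that “reaction appears to occur mainly at the solid surface”, gives 40% (34% to 45%), 47% (41% to 52%) and 51% (45% to 57%), with the trend it rises; our figures stand below it for zeta and alpha and above it for epsilon.

The flasks give 34.8%, 43.8% and 50.9%; the trend is it rises, by 16 points.

    X + D → L + E (k = 0.600 M⁻¹ h⁻¹)
    G ⇌ L, rate k2*(cs2 - [L]) while solid is left; crystals form when [L] > cs2 (solubility = 8.40 mM, k = 3.70 h⁻¹)
    D + L ⇌ Z, settled at all times (K = 5400 M⁻¹)
    2 D → Q (k = 0.360 M⁻¹ h⁻¹)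
    J ⇌ X, rate k5*(cs5 - [X]) while solid is left; crystals form when [X] > cs5 (solubility = 3.90 mM, k = 0.0470 h⁻¹)

Our weak link is the late gain: zeta gained 11 points after 5.00 d, more slowly than we reckoned. Reforged on zeta, the weight becomes 20 points. Now take a neighbouring flask, zeta with 75 mM of D. The ceiling 13.8 mM gives c_D 5.14 mM at 10 d, while the neighbouring flask holds 3.15 mM free, beside Z at 4.37 mM. The reforged weight gives E 45.3%, and the neighbouring flask gives 46.3%.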